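(The constants belong to no real substance; no experiment stands behind them.)

**The constants.** Of the constants, 24.2 M⁻¹ s⁻¹ for the quench by protic impurity stands far above 0.517 M⁻¹ s⁻¹ for coupling with the partner and 0.230 M⁻¹ s⁻¹ for dimerisation.

    intermediate ⇌ target (K1 = 2.53, k1 = 4.02 s⁻¹)
    2 starting material → homo dimer (k2 = 0.230 M⁻¹ s⁻¹)
    partner → decomposed reagent (k3 = 0.0123 s⁻¹)
    starting material + partner → intermediate + by-product (k4 = 0.517 M⁻¹ s⁻¹)
    starting material + protic impurity → quenched substrate (k5 = 24.2 M⁻¹ s⁻¹)
    intermediate ⇌ isomer of the product (K6 = 11, k6 = 0.0837 s⁻¹)

- gamma: starting material 0.10 M; partner 0.600 equiv; protic impurity 0.0500 M; time 15 s
- epsilon: starting material 0.10 M; partner 0.600 equiv; protic impurity 0.0500 M; time 30 s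

- percentages count the starting material that a species holds: one homo dimer counts as two
- a step written with two of one species runs at k times the square of its concentration and takes two of it each time
- run time (gamma): 15 s

1. which of these there is most of at the end, counted by the starting material in it, gamma (intermediate / target / starting material / isomer of the product)
2. which of these there is most of at the end, counted by the starting material in it, epsilon (intermediate / target / starting material / isomer of the product)
3. the largest of these amounts at the end, in percent of the starting material charged, gamma
4. the largest of these amounts at the end, in percent of the starting material charged, epsilon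

**Starting rate.** Our reckoning follows one rate: the fraction of starting material lost per second. In gamma the quench opens at 1.21 s⁻¹. It takes half of the charge and spares 50.0 %. Each survivor then goes at 0.0310 s⁻¹ by coupling plus 0.0230 s⁻¹ by dimerisation, which makes 0.0540 s⁻¹. We call this sum, taken with the partner as charged and the survivors at their full level, the survivor rate, a pseudo-first-order constant for that one moment. The quench is much faster, so we let it finish first.

**The slowing.** The dimerisation term falls in step with the survivors. The partner term falls through coupling and through decomposition; decomposition's own factor by 15 s is 0.832, and coupling lowers it further. We let the whole rate fall with the survivors, an approximation. The decay then integrates in closed form: the survivors keep one over one plus the survivor rate times the time.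

That factor is 0.552 at 15 s and 0.382 at 30 s, so we commit to 27.6 % in gamma and 19.1 % in epsilon. Coupling takes the share 0.574 of these later losses, so the coupled products together hold 12.9 % in gamma and 17.8 % in epsilon. Both are less than the starting material, which is our answer for each flask.

**The forecast.** It names starting material for gamma and starting material for epsilon, at 26 % (24.5 % to 27.5 %) and 17.7 % (16.3 % to 19.2 %); in its words, “Starting material therefore remains the largest in both runs”. Our percentages are higher.

**The flask.** It gives starting material at 25.9 % in gamma and starting material at 17.5 % in epsilon, there 8.5 percentage points above target. In gamma half of the quench's turnover was done by 0.340 s, and >99.9 % of it by 7.50 s, when protic impurity stood at 0.0334 % of its charge. Coupling and dimerisation then ran on the survivors, with the partner at 76.9 % of its charge at that time and 62.5 % at 15 s. Our reckoning stood 1.7 points above gamma and 1.6 points above epsilon.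

**Second flask.** The neighbour of gamma with 0.013 M of protic impurity spares 87.0 %, and its survivor rate is 0.0710 s⁻¹, higher than in gamma. The same factor gives 42.1 % at 15 s; that flask held 41.3 %.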